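Ring A is disconnected at C8–C8a: its four contiguous oxygen-bearing carbons C5, C6, C7 and C8 are taken from the four carbons of dimethyl squarate, and the C4a–C8a bond is the C5=C6 double bond of a preformed 2-aryl-4-pyranone that already holds rings B and C. In one thermolysis a cyclobutenone opens to a dienylketene, ring A closes by six-electron electrocyclisation onto pyranone C6, and tautomerisation aromatises it, so the whole flavone core appears with every ring A oxygen in place. The precursor is a racemic 2,3,4-trimethoxycyclobutenone carrying the 6-aryl-4-oxopyran-3-yl group on its quaternary C4.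

Key step: step 5

Assumption: 4-(benzyloxy)benzoyl chloride is taken as a purchased reagent; it is otherwise one operation from the acid with oxalyl chloride.

Remarks: the target has no stereocentre. Compounds 9, 10 and 12 are racemic, and their single stereocentre is erased in step 5. Pyranone atoms are numbered O1, C2 (aryl), C3, C4 (C=O), C5, C6; flavone numbering is used from 12 onward.

Step 1
Reactants: 1 (E)-4-methoxybut-3-en-2-one; 2 4-(benzyloxy)benzoyl chloride
Product: 5 2-[4-(benzyloxy)phenyl]-4H-pyran-4-one, via lithium dienolate 3 (not isolated), via enolised 1,3-diketone 4 (not isolated)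
Conditions: 1 (2.1 equiv), LiN(SiMe3)2 (2.1 equiv), THF, −78 °C; 2 (1 equiv), −78 °C; aq. NH4Cl; crude 4, CF3CO2H (cat.), CH2Cl2, rt
Reagents that add atoms: none
Why: Claisen-type C-acylation of the kinetic lithium dienolate (the second equivalent of enolate takes up the acidic diketone proton), then acid-catalysed 6-endo oxa-Michael addition of the enol oxygen to the β-methoxyenone with loss of methanol, is an established entry to 2-substituted 4-pyranones, and the benzyl ether is inert to both stages.

Step 2
Reactants: 5 2-[4-(benzyloxy)phenyl]-4H-pyran-4-one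
Product: 6 2-[4-(benzyloxy)phenyl]-5-iodo-4H-pyran-4-one
Conditions: I2 (1.5 equiv), pyridine, CH2Cl2, 0 °C to rt, dark
Reagents that add atoms: iodine, II
Why: Amine-triggered α-iodination of a β-alkoxyenone (Baylis–Hillman-type addition, iodination, elimination): pyridine adds reversibly at the unsubstituted C6, the enolate is iodinated at C5 and pyridine is expelled, which should favour C5 over the aryl-flanked C3 and leave the benzyloxyphenyl ring untouched.

Step 3
Reactants: 6 2-[4-(benzyloxy)phenyl]-5-iodo-4H-pyran-4-one; 7 dimethyl squarate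
Product: 9 racemic 4-{6-[4-(benzyloxy)phenyl]-4-oxo-4H-pyran-3-yl}-4-hydroxy-2,3-dimethoxycyclobut-2-en-1-one, via pyranonylmagnesium chloride 8 (not isolated)
Conditions: iPrMgCl·LiCl (1.05 equiv), THF, −40 °C, 30 min; cannulate into 7 (1.3 equiv), THF, −78 to −40 °C; aq. NH4Cl at low temperature
Reagents that add atoms: none
Why: Iodine–magnesium exchange on α-iodo-β-alkoxyenones (as with 5-iodo-1,3-dioxin-4-ones) is fast at low temperature and outruns attack on the vinylogous ester carbonyl, and the alkenyl Grignard reagent then adds 1,2 to one of the two equivalent ketone carbonyls of the squarate, forming the quaternary carbinol centre as a racemate.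

Step 4
Reactants: 9 racemic 4-{6-[4-(benzyloxy)phenyl]-4-oxo-4H-pyran-3-yl}-4-hydroxy-2,3-dimethoxycyclobut-2-en-1-one
Product: 10 racemic 4-{6-[4-(benzyloxy)phenyl]-4-oxo-4H-pyran-3-yl}-2,3,4-trimethoxycyclobut-2-en-1-one
Conditions: MeI (10 equiv), Ag2O (2 equiv), 4 Å molecular sieves, MeCN, rt, dark
Reagents that add atoms: iodomethane, CI
Why: Purdie-type O-methylation with Ag2O and MeI etherifies the tertiary cyclobutenol under nearly neutral conditions, so no free alkoxide builds up that could open the strained ring, and 9 has no other acidic hydrogen.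

Step 5
Reactants: 10 racemic 4-{6-[4-(benzyloxy)phenyl]-4-oxo-4H-pyran-3-yl}-2,3,4-trimethoxycyclobut-2-en-1-one
Product: 13 4'-(benzyloxy)-8-hydroxy-5,6,7-trimethoxyflavone, via dienylketene 11 (not isolated), via 8aH-chromene-4,8-dione 12 (not isolated)
Conditions: p-xylene (0.01 M, dry, degassed), reflux (138 °C), Ar
Reagents that add atoms: none
Why: Heat opens the cyclobutenone by conrotatory four-electron electrocyclic ring opening to dienylketene 11, the C4 methoxy donor rotating outward so that the pyranonyl group lies cis to the ketene (a ketene opened the other way can only reclose). The ketene C=C, the dimethoxy-substituted C=C and the pyranone C5=C6 bond then form a hexatriene that closes ring A in disrotatory six-electron fashion (6π electrocyclisation, new bond C8–C8a), and enolisation of the C8a hydrogen of dienone 12 to the former ketene oxygen aromatises the ring and gives the C8 phenol. The closest known reaction type is the Moore-type ring expansion of squarate-derived 4-aryl-, 4-heteroaryl- and 4-alkenyl-4-alkoxycyclobutenones to monoprotected hydroquinones; a pyran-4-on-3-yl group has not, as far as is known, served as the unsaturated arm, but its C5=C6 bond is a cyclic β-alkoxyvinyl unit with little aromatic stabilisation to give up. No stereocentre is created, since the C4 centre of 10 and the C8a centre of 12 are both erased. The step needs regioselective closure, which is structural because the only olefinic neighbour of the attachment carbon is C6 (the other neighbour is the C4 carbonyl carbon), and it needs the ketene to cyclise before it is intercepted, which high dilution in a dry, degassed, non-nucleophilic solvent should secure.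

Step 6
Reactants: 13 4'-(benzyloxy)-8-hydroxy-5,6,7-trimethoxyflavone
Product: 14 4'-(benzyloxy)-5,6,7,8-tetramethoxyflavone
Conditions: MeI (3 equiv), K2CO3 (2 equiv), acetone, reflux
Reagents that add atoms: iodomethane, CI
Why: Williamson O-methylation of the only free phenol, for which K2CO3 is basic enough and to which the pyranone, the methyl ethers and the benzyl ether are stable.

Step 7
Reactants: 14 4'-(benzyloxy)-5,6,7,8-tetramethoxyflavone
Product: 15 4'-hydroxy-5,6,7,8-tetramethoxyflavone
Conditions: H2 (1 atm), 10% Pd/C, EtOAc/MeOH, rt, stopped when 14 is consumed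
Reagents that add atoms: none
Why: Catalytic hydrogenolysis of the benzyl aryl ether over palladium on carbon should be much faster than reduction of the vinylogous-ester C2=C3 bond of the flavone and leaves the methyl ethers alone.

Compound list
1 | (E)-4-methoxybut-3-en-2-one | CO/C=C/C(C)=O | starting material
2 | 4-(benzyloxy)benzoyl chloride | O=C(Cl)c1ccc(OCc2ccccc2)cc1 | starting material
3 | lithium (3E)-4-methoxybuta-1,3-dien-2-olate | C=C(O[Li])/C=C/OC | intermediate
4 | (4E)-1-[4-(benzyloxy)phenyl]-5-methoxypent-4-ene-1,3-dione (largely enolised) | CO/C=C/C(=O)CC(=O)c1ccc(OCc2ccccc2)cc1 | intermediate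
5 | 2-[4-(benzyloxy)phenyl]-4H-pyran-4-one | O=c1ccoc(-c2ccc(OCc3ccccc3)cc2)c1 | intermediate
6 | 2-[4-(benzyloxy)phenyl]-5-iodo-4H-pyran-4-one | O=c1cc(-c2ccc(OCc3ccccc3)cc2)occ1I | intermediate
7 | dimethyl squarate (3,4-dimethoxycyclobut-3-ene-1,2-dione) | COC1=C(OC)C(=O)C1=O | starting material
8 | {6-[4-(benzyloxy)phenyl]-4-oxo-4H-pyran-3-yl}magnesium chloride (LiCl complex) | O=c1cc(-c2ccc(OCc3ccccc3)cc2)occ1[Mg]Cl | intermediate
9 | racemic 4-{6-[4-(benzyloxy)phenyl]-4-oxo-4H-pyran-3-yl}-4-hydroxy-2,3-dimethoxycyclobut-2-en-1-one | COC1=C(OC)C(O)(c2coc(-c3ccc(OCc4ccccc4)cc3)cc2=O)C1=O | intermediate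
10 | racemic 4-{6-[4-(benzyloxy)phenyl]-4-oxo-4H-pyran-3-yl}-2,3,4-trimethoxycyclobut-2-en-1-one | COC1=C(OC)C(OC)(c2coc(-c3ccc(OCc4ccccc4)cc3)cc2=O)C1=O | intermediate
11 | (3Z)-4-{6-[4-(benzyloxy)phenyl]-4-oxo-4H-pyran-3-yl}-2,3,4-trimethoxybuta-1,3-dien-1-one (dienylketene) | COC(=C=O)/C(OC)=C(/OC)c1coc(-c2ccc(OCc3ccccc3)cc2)cc1=O | intermediate
12 | racemic 2-[4-(benzyloxy)phenyl]-5,6,7-trimethoxy-8aH-chromene-4,8-dione | COC1=C(OC)C(=O)C2OC(-c3ccc(OCc4ccccc4)cc3)=CC(=O)C2=C1OC | intermediate
13 | 4'-(benzyloxy)-8-hydroxy-5,6,7-trimethoxyflavone | COc1c(OC)c(OC)c2c(=O)cc(-c3ccc(OCc4ccccc4)cc3)oc2c1O | intermediate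
14 | 4'-(benzyloxy)-5,6,7,8-tetramethoxyflavone | COc1c(OC)c(OC)c2c(=O)cc(-c3ccc(OCc4ccccc4)cc3)oc2c1OC | intermediate
15 | 4'-hydroxy-5,6,7,8-tetramethoxyflavone | COc1c(OC)c(OC)c2c(=O)cc(-c3ccc(O)cc3)oc2c1OC | target

Total step count: 7
Longest linear sequence: 7 steps (1 and 2 to 15; dimethyl squarate 7 enters at step 3)

Steps most likely to fail

Step 5. The electrocyclisation onto the cross-conjugated pyranone double bond may be slower than loss of the ketene by dimerisation or capture by adventitious nucleophiles, so that ring A does not form. The fallback buys ring A instead of building it and sets out from 2. O-Acylation of the known 2'-hydroxy-3',4',5',6'-tetramethoxyacetophenone (CC(=O)c1c(O)c(OC)c(OC)c(OC)c1OC) with 2 in pyridine should give 2-acetyl-3,4,5,6-tetramethoxyphenyl 4-(benzyloxy)benzoate F1. KOH in pyridine at 50 °C should then move the aroyl group to carbon (Baker–Venkataraman rearrangement) to give 1-[4-(benzyloxy)phenyl]-3-(2-hydroxy-3,4,5,6-tetramethoxyphenyl)propane-1,3-dione F2. Acid-catalysed cyclodehydration (p-toluenesulfonic acid, toluene, reflux) should close ring C and return to the route at 14, leaving step 7 unchanged.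

Step 3. The magnesiated pyranone may collapse by β-elimination of the ring oxygen, or the isopropyl Grignard reagent may add to the pyranone before the exchange is complete. The fallback sets out from 6 and replaces exchange by oxidative insertion. Zinc dust with LiCl in THF at rt should insert into the C–I bond to give {6-[4-(benzyloxy)phenyl]-4-oxo-4H-pyran-3-yl}zinc iodide F3, a non-basic organometallic that tolerates the pyranone and can be formed in the presence of the electrophile. Its MgCl2-promoted addition to a ketone carbonyl of 7 should return to the route at 9.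

Step 2. Iodination may go to C3 or to the benzyloxyphenyl ring, or the partly aromatic pyranone may not react under the amine-triggered conditions. The fallback places the iodine before the ring exists and sets out from 1. Treating 1 with I2 and pyridine in CH2Cl2 should give (Z)-3-iodo-4-methoxybut-3-en-2-one F4, in which only one vinylic position is open to substitution. LiN(SiMe3)2 in THF at −78 °C should give lithium (3Z)-3-iodo-4-methoxybuta-1,3-dien-2-olate F5, and acylation with 2 should give (4Z)-1-[4-(benzyloxy)phenyl]-4-iodo-5-methoxypent-4-ene-1,3-dione F6. Catalytic CF3CO2H in CH2Cl2 should then close the ring with loss of methanol and return to the route at 6.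

Further compounds
F1 | step 5 | 2-acetyl-3,4,5,6-tetramethoxyphenyl 4-(benzyloxy)benzoate | CC(=O)c1c(OC)c(OC)c(OC)c(OC)c1OC(=O)c1ccc(OCc2ccccc2)cc1
F2 | step 5 | 1-[4-(benzyloxy)phenyl]-3-(2-hydroxy-3,4,5,6-tetramethoxyphenyl)propane-1,3-dione | COc1c(O)c(C(=O)CC(=O)c2ccc(OCc3ccccc3)cc2)c(OC)c(OC)c1OC
F3 | step 3 | {6-[4-(benzyloxy)phenyl]-4-oxo-4H-pyran-3-yl}zinc iodide | O=c1cc(-c2ccc(OCc3ccccc3)cc2)occ1[Zn]I
F4 | step 2 | (Z)-3-iodo-4-methoxybut-3-en-2-one | CO/C=C(\I)C(C)=O
F5 | step 2 | lithium (3Z)-3-iodo-4-methoxybuta-1,3-dien-2-olate | CO/C=C(\I)C(=C)O[Li]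
F6 | step 2 | (4Z)-1-[4-(benzyloxy)phenyl]-4-iodo-5-methoxypent-4-ene-1,3-dione | CO/C=C(\I)C(=O)CC(=O)c1ccc(OCc2ccccc2)cc1
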